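## Retrosynthetic overview

1. Andilesin A (23) ⇐ Baeyer–Villiger expansion of ring A plus C–B oxidation in one flask ⇐ Δ1-3-keto C7' boronate 21 ⇐ conjugate borylation of alkylidene lactone 18.
2. 18 ⇐ intramolecular Diels–Alder reaction (bonds C8–C3a' and C12–C6'; cyclopentane and bicyclo[2.2.2]octane in one event) of the exocyclic-alkene decalin dienone 17.
3. 17 ⇐ allylsilane-terminated epoxy-polyene bicyclisation (carbocyclic rings A and B) of the dearomatised polyene 16.
4. 16 ⇐ catalyst-controlled dearomative C-alkylation of phthalide phenol 15 with allylic bromide 12 (bond C11–C4').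
5. 12 ⇐ geranyl acetate by Shi epoxidation (first stereocentre), butynoate homologation and syn-silylmethylcupration; 15 ⇐ 4-methoxy-3,5-dimethylbenzoic acid. Ring order: γ-lactone (arene stage) → carbocycles A and B → cyclopentane plus bicyclooctane → ε-lactone.

Assumption: the SMILES is taken as drawn (C9–H cis to the C10 methyl); locants are terpenoid C1–C12 (C11 = CH2 on C9, C12 = methylene carbon on C8), primed phthalide carbons as in 2-benzofuran-1(3H)-one (C1' lactone C=O, C3' OCH2, C5' ketone), and dodecane locants for chain compounds 7–12.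

## Route

Step 1
Reactants: 1 geranyl acetate
Product: 2 (S)-6,7-epoxygeranyl acetate [(2E)-5-[(2S)-3,3-dimethyloxiran-2-yl]-3-methylpent-2-en-1-yl acetate]
Conditions: ent-Shi ketone (L-fructose-derived, 30 mol %), KHSO5 (as 2KHSO5·KHSO4·K2SO4), K2CO3, Bu4NHSO4, MeCN/(MeO)2CH2/aq. buffer pH 10.5, 0 °C
Reagents that add atoms: potassium peroxymonosulfate KHSO5, [K+].OOS(=O)(=O)[O-]
Why: Shi asymmetric epoxidation (chiral dioxirane, spiro transition state) attacks only the remote 6,7-alkene because the 2,3-alkene is deactivated by the allylic acetate, and the L-fructose-derived ketone gives the (6S)-epoxide, the centre that becomes C3 and relays all terpenoid stereochemistry.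

Step 2
Reactants: 2 (S)-6,7-epoxygeranyl acetate
Product: 3 (S)-6,7-epoxygeraniol
Conditions: K2CO3 (0.2 equiv), MeOH, 0 °C
Reagents that add atoms: none
Why: Carbonate-catalysed transesterification (methanolysis) removes the acetate without touching the trisubstituted epoxide.

Step 3
Reactants: 3 (S)-6,7-epoxygeraniol
Product: 5 (S)-6,7-epoxygeranyl bromide, via allylic mesylate 4 (not isolated)
Conditions: MsCl, Et3N, THF, −40 °C; then LiBr, 0 °C
Reagents that add atoms: lithium bromide LiBr, [Li+].[Br-]
Why: Mesylation followed by SN2 displacement with bromide at the primary allylic carbon is non-acidic, so the epoxide and the E-alkene survive.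

Step 4
Reactants: 5 (S)-6,7-epoxygeranyl bromide, 6 but-2-ynoic acid
Product: 8 methyl (6E,10S)-10,11-epoxy-7,11-dimethyldodec-6-en-2-ynoate, via lithium ynoate 7 (not isolated)
Conditions: 6, LiN(iPr)2 (2 equiv per 6), THF/DMPU, −78 °C; 5, −78 → 0 °C; then MeI, 23 °C
Reagents that add atoms: iodomethane, CI
Why: The but-2-ynoic acid dianion is alkylated at its γ (propargylic) carbon by the allylic bromide (SN2), and the resulting carboxylate is O-methylated in the same flask; the epoxide centre is not involved.

Step 5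
Reactants: 8 methyl (6E,10S)-10,11-epoxy-7,11-dimethyldodec-6-en-2-ynoate
Product: 9 methyl (2E,6E,10S)-10,11-epoxy-7,11-dimethyl-3-[(trimethylsilyl)methyl]dodeca-2,6-dienoate (ester cis to the C4 chain)
Conditions: Me3SiCH2Li (2.4 equiv), CuI (1.2 equiv), THF, −30 °C; 8, −78 °C; NH4Cl (aq)
Reagents that add atoms: (trimethylsilyl)methyllithium Me3SiCH2Li, [Li]C[Si](C)(C)C
Why: Syn-carbocupration (cuprate conjugate addition to the ynoate) at −78 °C and stereoretentive protonation place the C4 chain cis to the ester, the geometry that later puts the C9 substituent axial (C9–H β), and install the allylsilane terminator.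

Step 6
Reactants: 9 the silyl enoate
Product: 10 (2E,6E,10S)-10,11-epoxy-7,11-dimethyl-3-[(trimethylsilyl)methyl]dodeca-2,6-dien-1-ol
Conditions: iBu2AlH (2.3 equiv), CH2Cl2, −78 °C
Reagents that add atoms: none
Why: 1,2-Reduction of the enoate to the allylic alcohol by iBu2AlH at −78 °C leaves the epoxide, allylsilane and alkene geometry intact.

Step 7
Reactants: 10 the allylic alcohol
Product: 12 (2E,6E,10S)-1-bromo-10,11-epoxy-7,11-dimethyl-3-[(trimethylsilyl)methyl]dodeca-2,6-diene (CH2Br cis to the C4 chain), via allylic mesylate 11 (not isolated)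
Conditions: MsCl, Et3N, THF, −40 °C; then LiBr, 0 °C; used crude at once
Reagents that add atoms: lithium bromide LiBr, [Li+].[Br-]
Why: The same mesylation/SN2 bromide displacement as step 3 gives the primary allylic bromide without acid, keeping the epoxide and allylsilane.

Step 8
Reactants: 13 4-methoxy-3,5-dimethylbenzoic acid
Product: 14 5-methoxy-4,6-dimethyl-2-benzofuran-1(3H)-one
Conditions: Pd(OAc)2 (10 mol %), K2HPO4 (3 equiv), CH2Br2, 140 °C
Reagents that add atoms: dibromomethane, BrCBr
Why: Carboxylate-directed ortho C–H alkylation by palladium with CH2Br2 followed by intramolecular SN2 lactonisation gives the phthalide, and the two ortho positions are equivalent so only one product can form.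

Step 9
Reactants: 14 5-methoxy-4,6-dimethyl-2-benzofuran-1(3H)-one
Product: 15 5-hydroxy-4,6-dimethyl-2-benzofuran-1(3H)-one
Conditions: BBr3, CH2Cl2, −78 → 0 °C; H2O
Reagents that add atoms: none
Why: BBr3 cleavage of the aryl methyl ether frees the phenol, and the phthalide lactone tolerates these conditions.

Step 10
Reactants: 15 5-hydroxy-4,6-dimethyl-2-benzofuran-1(3H)-one, 12 the allylic bromide
Product: 16 (4R)-4-[(2E,6E,10S)-10,11-epoxy-7,11-dimethyl-3-[(trimethylsilyl)methyl]dodeca-2,6-dien-1-yl]-4,6-dimethyl-2-benzofuran-1,5(3H,4H)-dione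
Conditions: N-isopropyl-1,1'-binaphthyl-2,2'-diamine bis[3,5-bis(trifluoromethyl)phenyl]urea (10 mol %; the enantiomer that delivers 4'R is fixed in a first screen), Cs2CO3 (powder), PhMe, −20 °C
Reagents that add atoms: none
Why: Proposed new method: hydrogen-bonding phase-transfer catalysis applied to an alkylative phenol dearomatisation, in which the chiral bis-urea extracts the caesium phenoxide of 15 from the solid base as an N–H···O− complex that masks oxygen (suppressing O-alkylation) and exposes one face of C4' (the ortho carbon whose alkylation keeps the butenolide C3a'=C7a' bond endocyclic, whereas C6' attack would leave two exocyclic alkenes on the five-membered ring), so SN2 attack on the primary allylic bromide forms C11–C4' and the (4'R) quaternary centre under catalyst control; the closest known reaction types are hydrogen-bonding phase-transfer catalysis with alkali-metal fluorides and the lithium-phenoxide alkylative dearomatisation of 2,6-dialkylphenols with allylic bromides.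

Step 11
Reactants: 16 the dearomatised polyene
Product: 18 hexacyclic Diels–Alder adduct (3β-hydroxy; new bonds C8–C3a' and C12–C6'; C5' ketone; C7'=C7a' alkene conjugated to the γ-lactone), via decalin dienone 17 (not isolated)
Conditions: MeAlCl2 (3 equiv), CH2Cl2, −78 °C; aq. NaHCO3 work-up; then PhMe, BHT, 110 °C
Reagents that add atoms: none
Why: Epoxide-initiated cation–olefin bicyclisation through a chair–chair transition state lets the (10S)-epoxide fix 3β-OH, 5α-H and 10β-CH3, the cis C2 alkene places the CH2–dienone group axial (C9–H β) and the β-silyl cation collapses only to the C8=C12 exocyclic alkene (allylsilane termination), after which the electron-poor cyclohexa-2,4-dienone adds across that alkene from the α-face in an inverse-demand intramolecular Diels–Alder reaction whose three-atom tether dictates C8, C3a' and C6' and allows only the (4'R) epimer to react.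

Step 12
Reactants: 18 the Diels–Alder adduct
Product: 19 C7' pinacol boronate (H at C7a', Bpin at C7'; C7'–B and the C7a'–C1' bond both on the face towards the C5' ketone bridge)
Conditions: CuCl (10 mol %), 1,3-dimesitylimidazolium chloride (10 mol %), NaOtBu (30 mol %), B2pin2, MeOH (2 equiv), THF, 23 °C
Reagents that add atoms: bis(pinacolato)diboron, CC1(C)OB(OC1(C)C)B1OC(C)(C)C(C)(C)O1
Why: Copper–boryl conjugate addition (β-borylation) to the strained α-alkylidene lactone should deliver boron to C7' from the face syn to the C5' ketone bridge (away from the C12 methylene and ring B), and protonation at C7a' should give the epimer whose lactone carbonyl lies beside the C4' methyl and not ring B, so the C–B bond stands where the hydroxyl is needed.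

Step 13
Reactants: 19 the boronate
Product: 21 Δ1-3-keto boronate (4,4-dimethyl-1-en-3-one in ring A), via C3 ketone 20 (not isolated)
Conditions: IBX (4 equiv), DMSO, 75 °C
Reagents that add atoms: none
Why: IBX oxidises the C3 alcohol and then dehydrogenates the ketone (IBX α,β-dehydrogenation) to the enone, C2 being the only enolisable position because the C5' ketone lies between two quaternary carbons, while the secondary boronate and the lactone are inert.

Step 14
Reactants: 21 the Δ1-3-keto boronate
Product: 23 andilesin A, via lactone boronate 22 (not isolated)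
Conditions: mCPBA (3 equiv), CH2Cl2, 23 °C; then NaBO3·4H2O, THF/H2O, 23 °C
Reagents that add atoms: 3-chloroperoxybenzoic acid, OOC(=O)c1cccc(Cl)c1; sodium perborate NaBO3·4H2O, O[B-]1(O)OO[B-](O)(O)OO1.[Na+].[Na+]
Why: Baeyer–Villiger oxidation with migration of the tertiary C4 in preference to the vinyl carbon inserts oxygen between C3 and C4 to give the unsaturated ε-lactone (the C5' ketone is shielded by two quaternary α-carbons), and perborate oxidises the C–B bond with retention to the C7' alcohol.

## Compound list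

1 | geranyl acetate | CC(=O)OC/C=C(\C)CCC=C(C)C | starting material
2 | (S)-6,7-epoxygeranyl acetate | CC(=O)OC/C=C(\C)CC[C@@H]1OC1(C)C | intermediate
3 | (S)-6,7-epoxygeraniol | OC/C=C(\C)CC[C@@H]1OC1(C)C | intermediate
4 | (S)-6,7-epoxygeranyl methanesulfonate | CS(=O)(=O)OC/C=C(\C)CC[C@@H]1OC1(C)C | intermediate
5 | (S)-6,7-epoxygeranyl bromide | BrC/C=C(\C)CC[C@@H]1OC1(C)C | intermediate
6 | but-2-ynoic acid | CC#CC(=O)O | starting material
7 | lithium (6E,10S)-10,11-epoxy-7,11-dimethyldodec-6-en-2-ynoate | [Li+].[O-]C(=O)C#CCC/C=C(\C)CC[C@@H]1OC1(C)C | intermediate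
8 | methyl (6E,10S)-10,11-epoxy-7,11-dimethyldodec-6-en-2-ynoate | COC(=O)C#CCC/C=C(\C)CC[C@@H]1OC1(C)C | intermediate
9 | methyl (2E,6E,10S)-10,11-epoxy-7,11-dimethyl-3-[(trimethylsilyl)methyl]dodeca-2,6-dienoate | COC(=O)/C=C(/C[Si](C)(C)C)CC/C=C(\C)CC[C@@H]1OC1(C)C | intermediate
10 | (2E,6E,10S)-10,11-epoxy-7,11-dimethyl-3-[(trimethylsilyl)methyl]dodeca-2,6-dien-1-ol | OC/C=C(/C[Si](C)(C)C)CC/C=C(\C)CC[C@@H]1OC1(C)C | intermediate
11 | methanesulfonate of 10 | CS(=O)(=O)OC/C=C(/C[Si](C)(C)C)CC/C=C(\C)CC[C@@H]1OC1(C)C | intermediate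
12 | (2E,6E,10S)-1-bromo-10,11-epoxy-7,11-dimethyl-3-[(trimethylsilyl)methyl]dodeca-2,6-diene | BrC/C=C(/C[Si](C)(C)C)CC/C=C(\C)CC[C@@H]1OC1(C)C | intermediate
13 | 4-methoxy-3,5-dimethylbenzoic acid | COc1c(C)cc(cc1C)C(=O)O | starting material
14 | 5-methoxy-4,6-dimethyl-2-benzofuran-1(3H)-one | COc1c(C)cc2C(=O)OCc2c1C | intermediate
15 | 5-hydroxy-4,6-dimethyl-2-benzofuran-1(3H)-one | Oc1c(C)cc2C(=O)OCc2c1C | intermediate
16 | (4'R)-dearomatised polyene: 4,6-dimethyl-2-benzofuran-1,5(3H,4H)-dione carrying the chain of 12 at C4 | O=C1C(C)=CC2=C(COC2=O)[C@@]1(C)C/C=C(/C[Si](C)(C)C)CC/C=C(\C)CC[C@@H]1OC1(C)C | intermediate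
17 | decalin dienone: trans-decalin, 3β-OH (3S), 5α-H, 10β-CH3, C9–H β (C9–CH2 axial), exocyclic C8=C12, C11 bonded to the (4'R) dienone carbon | CC1(C)[C@@H](O)CC[C@@]2(C)[C@H]1CCC(=C)[C@H]2C[C@@]3(C)C(=O)C(C)=CC4=C3COC4=O | intermediate
18 | hexacyclic Diels–Alder adduct, 3β-hydroxy, C7'=C7a' alkylidene γ-lactone | CC1(C)[C@@H](O)CC[C@@]2(C)[C@H]1CC[C@]13C[C@]4(C)C(=O)[C@](C)(C[C@@H]21)[C@]31COC(=O)C1=C4 | intermediate
19 | C7' pinacol boronate of the 3β-alcohol | CC1(C)[C@@H](O)CC[C@@]2(C)[C@H]1CC[C@]13C[C@]4(C)C(=O)[C@](C)(C[C@@H]21)[C@]31COC(=O)[C@H]1[C@H]4B1OC(C)(C)C(C)(C)O1 | intermediate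
20 | C3 ketone boronate | CC1(C)C(=O)CC[C@@]2(C)[C@H]1CC[C@]13C[C@]4(C)C(=O)[C@](C)(C[C@@H]21)[C@]31COC(=O)[C@H]1[C@H]4B1OC(C)(C)C(C)(C)O1 | intermediate
21 | Δ1-3-keto boronate | CC1(C)C(=O)C=C[C@@]2(C)[C@H]1CC[C@]13C[C@]4(C)C(=O)[C@](C)(C[C@@H]21)[C@]31COC(=O)[C@H]1[C@H]4B1OC(C)(C)C(C)(C)O1 | intermediate
22 | ring A unsaturated ε-lactone C7' boronate | CC1(C)OC(=O)C=C[C@@]2(C)[C@H]1CC[C@]13C[C@]4(C)C(=O)[C@](C)(C[C@@H]21)[C@]31COC(=O)[C@H]1[C@H]4B1OC(C)(C)C(C)(C)O1 | intermediate
23 | andilesin A | CC1(C)OC(=O)C=C[C@@]2(C)[C@H]1CC[C@]13C[C@]4(C)C(=O)[C@](C)(C[C@@H]21)[C@]31COC(=O)[C@H]1[C@H]4O | target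

## Step count and risk

Total steps: 14. Longest linear sequence: 12 (steps 1–7 and 10–14, from geranyl acetate).

The three steps most likely to fail:

**Step 10 (the proposed new alkylation).** O-alkylation, C6' attack or poor facial control may dominate. The fallback sets out from 15 and 12 and comes back at 16. It uses the known lithium-phenoxide alkylative dearomatisation (LiN(SiMe3)2, PhMe, 0 °C), where the tight lithium ion pair in a non-polar solvent favours ortho C-alkylation without any chiral control. It is expected to give 16 together with the (4'S) epimer F1, the O-alkylated aryl ether F2 and the C6'-alkylated regioisomer F3. 16 is separated by chromatography; any residual F1 is harmless because it cannot reach the alkene in step 11 and is removed there.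

**Step 11 (Lewis-acid bicyclisation and cycloaddition).** MeAlCl2 may trigger allyl shifts or dienone–phenol rearrangement of 16 before the epoxide opens. The fallback sets out from 8 and comes back at 17 by replacing cationic with radical termination. Me2CuLi adds to 8 to give methyl (2Z,6E,10S)-10,11-epoxy-3,7,11-trimethyldodeca-2,6-dienoate F4. iBu2AlH reduces it to the allylic alcohol F5, and its mesylate F6 with LiBr gives the bromide F7. Union with 15 as in step 10 gives the silicon-free dienone F8. Cp2TiCl (trivalent titanium, made from Cp2TiCl2 and Mn in THF) then opens the epoxide homolytically. The radical bicyclisation ends by loss of a C12 hydrogen to the exocyclic alkene, which is 17, and this is heated as in step 11 to give 18.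

**Step 12 (conjugate borylation).** The α-substituted, hindered enoate may react slowly or with the wrong facial or C7a' selectivity. The fallback sets out from 18 and comes back at 23, using an epoxide as the masked C7' hydroxyl. Nucleophilic epoxidation (tBuOOH, DBU) of the alkylidene lactone from the ketone-bridge face gives the α,β-epoxy lactone F9. IBX converts it through the epoxy ketone F10 into the epoxy enone F11. mCPBA effects the Baeyer–Villiger step to give the epoxy ε-lactone F12. Reductive opening at C7a' with sodium phenylselenide (PhSeSePh, NaBH4, AcOH, EtOH) gives 23.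

## Further compounds

F1 | step 10 | (4'S) epimer of 16 | O=C1C(C)=CC2=C(COC2=O)[C@]1(C)C/C=C(/C[Si](C)(C)C)CC/C=C(\C)CC[C@@H]1OC1(C)C
F2 | step 10 | aryl ether from O-alkylation of 15 by 12 | Cc1cc2C(=O)OCc2c(C)c1OC/C=C(/C[Si](C)(C)C)CC/C=C(\C)CC[C@@H]1OC1(C)C
F3 | step 10 | C6'-alkylated regioisomer of 16 (both epimers at the new centre) | O=C1C(C)=C2COC(=O)C2=CC1(C)C/C=C(/C[Si](C)(C)C)CC/C=C(\C)CC[C@@H]1OC1(C)C
F4 | step 11 | methyl (2Z,6E,10S)-10,11-epoxy-3,7,11-trimethyldodeca-2,6-dienoate | COC(=O)/C=C(/C)CC/C=C(\C)CC[C@@H]1OC1(C)C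
F5 | step 11 | (2Z,6E,10S)-10,11-epoxy-3,7,11-trimethyldodeca-2,6-dien-1-ol | OC/C=C(/C)CC/C=C(\C)CC[C@@H]1OC1(C)C
F6 | step 11 | methanesulfonate of F5 | CS(=O)(=O)OC/C=C(/C)CC/C=C(\C)CC[C@@H]1OC1(C)C
F7 | step 11 | (2Z,6E,10S)-1-bromo-10,11-epoxy-3,7,11-trimethyldodeca-2,6-diene | BrC/C=C(/C)CC/C=C(\C)CC[C@@H]1OC1(C)C
F8 | step 11 | silicon-free (4'R) dienone | O=C1C(C)=CC2=C(COC2=O)[C@@]1(C)C/C=C(/C)CC/C=C(\C)CC[C@@H]1OC1(C)C
F9 | step 12 | C7',C7a'-epoxy lactone of 18 | CC1(C)[C@@H](O)CC[C@@]2(C)[C@H]1CC[C@]13C[C@]4(C)C(=O)[C@](C)(C[C@@H]21)[C@]31COC(=O)[C@@]15O[C@@H]45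
F10 | step 12 | epoxy C3 ketone | CC1(C)C(=O)CC[C@@]2(C)[C@H]1CC[C@]13C[C@]4(C)C(=O)[C@](C)(C[C@@H]21)[C@]31COC(=O)[C@@]15O[C@@H]45
F11 | step 12 | epoxy Δ1-3-ketone | CC1(C)C(=O)C=C[C@@]2(C)[C@H]1CC[C@]13C[C@]4(C)C(=O)[C@](C)(C[C@@H]21)[C@]31COC(=O)[C@@]15O[C@@H]45
F12 | step 12 | epoxy ε-lactone | CC1(C)OC(=O)C=C[C@@]2(C)[C@H]1CC[C@]13C[C@]4(C)C(=O)[C@](C)(C[C@@H]21)[C@]31COC(=O)[C@@]15O[C@@H]45
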